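**Plan**

1. Numbering (target SMILES order): C1 (quaternary; CH3 and C12H2O), C2, C3, C4 (CH–CH3), C5, C6 (C=O), C7, C8 (C–CH3), C9, C10 and C11 (acyloxy), C12. Rings: cyclobutane C2–C3–C8–C7, cyclohexanone C3–C4–C5–C6–C7–C8, cycloheptane C1–C2–C7–C8–C9–C10–C11.
2. Enabling feature: C8 is a methyl-bearing cyclobutane carbon next to C3, a masked 1-methylcyclobutyl cation. That cation is the ring-expanded form of a (1-methylcyclopropyl)carbinyl cation at C3 of a bicyclo[4.1.0]heptane (cyclopropane C2–C7–C8).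
3. Cuts, after removing the three angelates and the C10 carbinol: C8–C9 and C2–C3 together (cationic step); then C3–O/C4–H (hydroboration), C3=C4 (metathesis), C7–C2/C7–C8 (carbenoid cyclopropanation), C2=C8 (Wittig), C1–allyl and C1–C11 (enolate alkylation, aldol).
4. Forward order: acyclic C9–C12 chain with C11 and C1 set, then the E alkene C2=C8, the cyclopropane (held as a lactone), the cyclohexene by ring-closing metathesis, ring expansion to the cyclobutane with closure of the seven-membered ring, and last the three angelates from three equivalents of angelic acid.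
5. Stereochemistry: C10 of (S)-lactaldehyde benzyl ether relays to C11 (chelation) and C1 (dianion alkylation). Alkene geometry, a chiral rhodium carboxamidate and the allylic quaternary C1 set C2/C7/C8. The cyclopropane directs hydroboration (C3, C4). The key step inverts C3 and retains C8. The C11 hydroxyl directs hydride to C10.

Key step: step 23

Assumption: (S)-2-(benzyloxy)propanal (otherwise two steps from ethyl (S)-lactate) and 1-methoxy-1-(trimethylsilyloxy)prop-1-ene are taken as purchasable; the tricyclic compounds 30–32 and 35 carry descriptors in the plan numbering.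

Abbreviations: BnO = benzyloxy; TBSO = tert-butyldimethylsilyloxy; TIPSO = triisopropylsilyloxy; group A = (2S,3S,4S)-4-(BnO)-1,3-bis(TBSO)-2-methylpentan-2-yl; group B = (2S,3S)-1,3-bis(TBSO)-2-methyl-4-(TIPSO)pent-4-en-2-yl.

**Route**

Step 1
Reactants: 1 (S)-2-(benzyloxy)propanal; 2 1-methoxy-1-(trimethylsilyloxy)prop-1-ene
Product: 3 methyl (3S,4S)-4-(benzyloxy)-3-hydroxy-2-methylpentanoate
Conditions: MgBr2·OEt2, CH2Cl2, −20 → 0 °C; aq. HCl work-up
Reagents that add atoms: none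
Why: Chelation-controlled Mukaiyama aldol addition, in which the magnesium chelate of the aldehyde and α-benzyloxy oxygens exposes the face anti to the C9 methyl group and so sets C11 as S, while the mixed configuration at C1 is erased in step 2.

Step 2
Reactants: 3 methyl (3S,4S)-4-(benzyloxy)-3-hydroxy-2-methylpentanoate
Product: 5 methyl (2R)-2-[(1S,2S)-2-(benzyloxy)-1-hydroxypropyl]-2-methylpent-4-enoate, via dilithium dianion 4 (not isolated)
Conditions: LiN(iPr)2 (2.3 equiv), THF, −78 → −20 °C; then allyl bromide, DMPU, −78 → −20 °C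
Reagents that add atoms: allyl bromide C=CCBr
Why: Fráter–Seebach alkylation, in which both C1 epimers converge on one chelated alkoxide–enolate and allyl bromide enters anti to the C11 alkoxide, setting the quaternary C1 (2R in the ester name, S in plan numbering) with the allyl group as the future C2.

Step 3
Reactants: 5 methyl (2R)-2-[(1S,2S)-2-(benzyloxy)-1-hydroxypropyl]-2-methylpent-4-enoate
Product: 6 (2S,3S,4S)-4-(benzyloxy)-2-methyl-2-(prop-2-en-1-yl)pentane-1,3-diol
Conditions: LiAlH4, THF, 0 → 25 °C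
Reagents that add atoms: none
Why: LiAlH4 reduction of the hindered ester to the primary alcohol that becomes C12–OH, with no change at any stereocentre.

Step 4
Reactants: 6 (2S,3S,4S)-4-(benzyloxy)-2-methyl-2-(prop-2-en-1-yl)pentane-1,3-diol
Product: 7 (2S,3S,4S)-4-(BnO)-1,3-bis(TBSO)-2-methyl-2-(prop-2-en-1-yl)pentane
Conditions: tBuMe2SiOTf (2.5 equiv), 2,6-lutidine, CH2Cl2, −78 → 0 °C
Reagents that add atoms: tert-butyldimethylsilyl trifluoromethanesulfonate CC(C)(C)[Si](C)(C)OS(=O)(=O)C(F)(F)F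
Why: Silyl triflate silylation, forceful enough to protect the neopentyl primary and the hindered secondary hydroxyl in one operation.

Step 5
Reactants: 7 (2S,3S,4S)-4-(BnO)-1,3-bis(TBSO)-2-methyl-2-(prop-2-en-1-yl)pentane
Product: 8 (2S,3S,4S)-4-(BnO)-1,3-bis(TBSO)-2-methyl-2-[(1E)-prop-1-en-1-yl]pentane
Conditions: RuHCl(CO)(PPh3)3 (5 mol %), toluene, 80 °C
Reagents that add atoms: none
Why: Ruthenium hydride-catalysed alkene isomerisation, which moves the terminal double bond by one position to the more stable disubstituted alkene and stops there because C1 is quaternary (the alkene geometry is irrelevant for step 6).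

Step 6
Reactants: 8 (2S,3S,4S)-4-(BnO)-1,3-bis(TBSO)-2-methyl-2-[(1E)-prop-1-en-1-yl]pentane
Product: 10 (2S,3S,4S)-4-(BnO)-3-(TBSO)-2-[(TBSO)methyl]-2-methylpentanal, via ozonide 9 (not isolated)
Conditions: O3, CH2Cl2, −78 °C; then PPh3, −78 → 25 °C
Reagents that add atoms: ozone [O-][O+]=O
Why: Ozonolysis with reductive work-up cleaves the propenyl group to the C2 aldehyde, which has no α-hydrogen and therefore cannot epimerise at C1.

Step 7
Reactants: 10 (2S,3S,4S)-4-(BnO)-3-(TBSO)-2-[(TBSO)methyl]-2-methylpentanal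
Product: 11 ethyl (2E,4S,5S,6S)-6-(BnO)-5-(TBSO)-4-[(TBSO)methyl]-2,4-dimethylhept-2-enoate
Conditions: Ph3P=C(CH3)CO2Et, toluene, 110 °C
Reagents that add atoms: ethyl 2-(triphenylphosphoranylidene)propanoate CCOC(=O)C(C)=P(c1ccccc1)(c1ccccc1)c1ccccc1
Why: Wittig olefination with a stabilised ylide, which gives the E trisubstituted enoate (C1 trans to the ester carbon C3), the geometry that later places C1 exo on the cyclopropane.

Step 8
Reactants: 11 ethyl (2E,4S,5S,6S)-6-(BnO)-5-(TBSO)-4-[(TBSO)methyl]-2,4-dimethylhept-2-enoate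
Product: 12 (2E,4S,5S,6S)-6-(BnO)-5-(TBSO)-4-[(TBSO)methyl]-2,4-dimethylhept-2-en-1-ol
Conditions: iBu2AlH, CH2Cl2, −78 °C
Reagents that add atoms: none
Why: 1,2-Reduction of the enoate with iBu2AlH to the allylic alcohol (C3), with retention of the alkene geometry.

Step 9
Reactants: 12 (2E,4S,5S,6S)-6-(BnO)-5-(TBSO)-4-[(TBSO)methyl]-2,4-dimethylhept-2-en-1-ol
Product: 14 (2E,4S,5S,6S)-6-(BnO)-5-(TBSO)-4-[(TBSO)methyl]-2,4-dimethylhept-2-en-1-yl diazoacetate, via bromoacetate 13 (not isolated)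
Conditions: BrCH2COBr, NaHCO3, MeCN, 0 °C; then TsNHNHTs, DBU, THF, 0 °C
Reagents that add atoms: bromoacetyl bromide BrCC(Br)=O; N,N'-bis(4-methylbenzenesulfonyl)hydrazine Cc1ccc(cc1)S(=O)(=O)NNS(=O)(=O)c1ccc(C)cc1
Why: O-Acylation with bromoacetyl bromide followed by substitution with N,N'-ditosylhydrazine and base-induced loss of two sulfinate ions, a mild two-stage diazoacetate synthesis that tolerates the silyl and benzyl ethers.

Step 10
Reactants: 14 (2E,4S,5S,6S)-6-(BnO)-5-(TBSO)-4-[(TBSO)methyl]-2,4-dimethylhept-2-en-1-yl diazoacetate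
Product: 15 (1R,5S,6R)-6-A-5-methyl-3-oxabicyclo[3.1.0]hexan-2-one
Conditions: dirhodium tetrakis[methyl 2-oxo-1-(3-phenylpropanoyl)imidazolidine-4-carboxylate], Rh2(MPPIM)4 (1 mol %, the antipode that gives (1R,5S,6R)-15), CH2Cl2, 40 °C, slow addition of 14
Reagents that add atoms: none
Why: Rhodium carboxamidate-catalysed intramolecular cyclopropanation of an allylic diazoacetate, in which syn addition of the carbenoid to the E alkene makes C1 exo (C3 and C6 cis, held in the lactone) and the chiral catalyst, supported by the allylic quaternary C1 whose methyl group lies on the attacked face, selects the alkene face so that C2, C7 and C8 arise as R, R and S.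

Step 11
Reactants: 15 (1R,5S,6R)-6-A-5-methyl-3-oxabicyclo[3.1.0]hexan-2-one
Product: 17 (1R,2S,3S)-3-A-2-formyl-N-methoxy-N,2-dimethylcyclopropane-1-carboxamide, via hydroxy amide 16 (not isolated)
Conditions: MeNH(OMe)·HCl, AlMe3, CH2Cl2, 0 → 25 °C; then Dess–Martin periodinane, NaHCO3, CH2Cl2, 0 °C
Reagents that add atoms: N,O-dimethylhydroxylamine hydrochloride CNOC.Cl
Why: Weinreb amide formation by aluminium amide opening of the lactone followed at once by Dess–Martin oxidation of the freed C3 carbinol, which forestalls relactonisation and touches no stereocentre (C8 is quaternary and the cyclopropyl C7–H is not acidic enough to epimerise).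

Step 12
Reactants: 17 (1R,2S,3S)-3-A-2-formyl-N-methoxy-N,2-dimethylcyclopropane-1-carboxamide
Product: 18 (1R,2S,3R)-3-A-2-ethenyl-N-methoxy-N,2-dimethylcyclopropane-1-carboxamide
Conditions: Ph3PCH3Br, KN(SiMe3)2, THF, −78 → 0 °C
Reagents that add atoms: methyltriphenylphosphonium bromide C[P+](c1ccccc1)(c1ccccc1)c1ccccc1.[Br-]
Why: Wittig methylenation of the hindered aldehyde, to which the Weinreb amide is inert at low temperature.

Step 13
Reactants: 18 (1R,2S,3R)-3-A-2-ethenyl-N-methoxy-N,2-dimethylcyclopropane-1-carboxamide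
Product: 19 1-[(1R,2S,3R)-3-A-2-ethenyl-2-methylcyclopropyl]-3-methylbut-3-en-1-one
Conditions: CH2=C(CH3)CH2MgCl, THF, −78 → −20 °C; cold aq. NH4Cl
Reagents that add atoms: 2-methylallylmagnesium chloride CC(=C)C[Mg]Cl
Why: Grignard addition to the Weinreb amide, which stops at the ketone because the magnesium chelate survives until the cold buffered quench that also keeps the β,γ double bond out of conjugation.

Step 14
Reactants: 19 1-[(1R,2S,3R)-3-A-2-ethenyl-2-methylcyclopropyl]-3-methylbut-3-en-1-one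
Product: 20 (1R,6S,7R)-7-A-4,6-dimethylbicyclo[4.1.0]hept-4-en-2-one
Conditions: (H2IMes)(PCy3)Cl2Ru=CHPh (second-generation Grubbs catalyst, 5 mol %), CH2Cl2, 40 °C
Reagents that add atoms: none
Why: Ring-closing metathesis of the cis-disposed vinyl and 2-methylallyl groups, which closes the six-membered ring through the trisubstituted C3=C4 bond with loss of ethene.

Step 15
Reactants: 20 (1R,6S,7R)-7-A-4,6-dimethylbicyclo[4.1.0]hept-4-en-2-one
Product: 21 (1R,6S,7R)-7-A-4,6-dimethylspiro[bicyclo[4.1.0]hept-4-ene-2,2'-[1,3]dioxolane]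
Conditions: Me3SiOCH2CH2OSiMe3, Me3SiOTf (5 mol %), CH2Cl2, −78 → −20 °C; pyridine quench
Reagents that add atoms: 1,2-bis(trimethylsilyloxy)ethane C[Si](C)(C)OCCO[Si](C)(C)C
Why: Silyl triflate-catalysed ketalisation with the bis-silyl ether of ethylene glycol, mild enough to protect the cyclopropyl ketone without shifting the β,γ double bond or opening the cyclopropane.

Step 16
Reactants: 21 (1R,6S,7R)-7-A-4,6-dimethylspiro[bicyclo[4.1.0]hept-4-ene-2,2'-[1,3]dioxolane]
Product: 23 (1R,4R,5S,6S,7R)-7-A-4,6-dimethylspiro[bicyclo[4.1.0]heptane-2,2'-[1,3]dioxolan]-5-ol, via alkylborane 22 (not isolated)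
Conditions: BH3·SMe2, THF, 0 → 25 °C; then NaOH, H2O2, 0 °C
Reagents that add atoms: hydrogen peroxide OO
Why: Hydroboration–oxidation, in which borane adds syn to the trisubstituted alkene with boron on the less substituted C3 and from the face anti to the cyclopropane carbon C2 (whose endo hydrogen shields the other face), so that oxidation with retention gives the C3 hydroxyl anti to the cyclopropane and the C4 methyl group cis to it.

Step 17
Reactants: 23 (1R,4R,5S,6S,7R)-7-A-4,6-dimethylspiro[bicyclo[4.1.0]heptane-2,2'-[1,3]dioxolan]-5-ol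
Product: 24 (1R,4R,5S,6S,7R)-7-A-4,6-dimethylspiro[bicyclo[4.1.0]heptane-2,2'-[1,3]dioxolan]-5-yl acetate
Conditions: Ac2O, DMAP, pyridine, CH2Cl2, 25 °C
Reagents that add atoms: acetic anhydride CC(=O)OC(C)=O
Why: DMAP-catalysed acetylation, which masks the hindered C3 hydroxyl while the oxidation level at C10 is changed.

Step 18
Reactants: 24 (1R,4R,5S,6S,7R)-7-A-4,6-dimethylspiro[bicyclo[4.1.0]heptane-2,2'-[1,3]dioxolan]-5-yl acetate
Product: 25 (1R,4R,5S,6S,7R)-7-[(2S,3S,4S)-1,3-bis(TBSO)-4-hydroxy-2-methylpentan-2-yl]-4,6-dimethylspiro[bicyclo[4.1.0]heptane-2,2'-[1,3]dioxolan]-5-yl acetate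
Conditions: H2 (1 atm), Pd(OH)2/C, EtOAc, 25 °C
Reagents that add atoms: none
Why: Hydrogenolysis of the benzyl ether, chemoselective because no alkene remains and the cyclopropane, acetate, ketal and silyl ethers are inert to it.

Step 19
Reactants: 25 (1R,4R,5S,6S,7R)-7-[(2S,3S,4S)-1,3-bis(TBSO)-4-hydroxy-2-methylpentan-2-yl]-4,6-dimethylspiro[bicyclo[4.1.0]heptane-2,2'-[1,3]dioxolan]-5-yl acetate
Product: 26 (1R,4R,5S,6S,7R)-7-[(2S,3S)-1,3-bis(TBSO)-2-methyl-4-oxopentan-2-yl]-4,6-dimethylspiro[bicyclo[4.1.0]heptane-2,2'-[1,3]dioxolan]-5-yl acetate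
Conditions: Dess–Martin periodinane, NaHCO3, CH2Cl2, 0 → 25 °C
Reagents that add atoms: none
Why: Dess–Martin oxidation of the secondary alcohol to the methyl ketone under buffered conditions that do not epimerise C11.

Step 20
Reactants: 26 (1R,4R,5S,6S,7R)-7-[(2S,3S)-1,3-bis(TBSO)-2-methyl-4-oxopentan-2-yl]-4,6-dimethylspiro[bicyclo[4.1.0]heptane-2,2'-[1,3]dioxolan]-5-yl acetate
Product: 27 (1R,4R,5S,6S,7R)-7-B-4,6-dimethylspiro[bicyclo[4.1.0]heptane-2,2'-[1,3]dioxolan]-5-yl acetate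
Conditions: KN(SiMe3)2 (1.05 equiv), THF, −78 °C; then iPr3SiOTf, −78 °C
Reagents that add atoms: triisopropylsilyl trifluoromethanesulfonate CC(C)[Si](C(C)C)(C(C)C)OS(=O)(=O)C(F)(F)F
Why: Kinetic enolisation of the methyl ketone at the unhindered methyl group (faster than deprotonation of the less acidic acetate) and O-silylation of the potassium enolate, which gives the terminal enol silane without the Lewis acid that could ionise the cyclopropylcarbinyl acetate.

Step 21
Reactants: 27 (1R,4R,5S,6S,7R)-7-B-4,6-dimethylspiro[bicyclo[4.1.0]heptane-2,2'-[1,3]dioxolan]-5-yl acetate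
Product: 28 (1R,4R,5S,6S,7R)-7-B-4,6-dimethylspiro[bicyclo[4.1.0]heptane-2,2'-[1,3]dioxolan]-5-ol
Conditions: iBu2AlH, CH2Cl2, −78 °C
Reagents that add atoms: none
Why: Reductive cleavage of the acetate with iBu2AlH at low temperature, to which the enol silane, the silyl ethers and the ketal are inert.

Step 22
Reactants: 28 (1R,4R,5S,6S,7R)-7-B-4,6-dimethylspiro[bicyclo[4.1.0]heptane-2,2'-[1,3]dioxolan]-5-ol
Product: 29 (1R,4R,5S,6S,7R)-7-B-4,6-dimethylspiro[bicyclo[4.1.0]heptane-2,2'-[1,3]dioxolan]-5-yl methanesulfonate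
Conditions: (MeSO2)2O, Et3N, CH2Cl2, −30 °C; cold NaHCO3 wash, used at once
Reagents that add atoms: methanesulfonic anhydride CS(=O)(=O)OS(C)(=O)=O
Why: O-Sulfonylation with methanesulfonic anhydride and triethylamine at low temperature in the absence of chloride, which gives the labile cyclopropylcarbinyl mesylate with retention at C3 for immediate use.

Step 23
Reactants: 29 (1R,4R,5S,6S,7R)-7-B-4,6-dimethylspiro[bicyclo[4.1.0]heptane-2,2'-[1,3]dioxolan]-5-yl methanesulfonate
Product: 30 tricyclic C10 ketone with C6 ethylene ketal, 11-TBSO and 12-TBSO groups (1S,2S,3S,4R,7R,8R,11S)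
Conditions: (CF3)2CHOH, 2,6-di-tert-butyl-4-methylpyridine, −20 → 0 °C (cold CH2Cl2 solution of crude 29 added)
Reagents that add atoms: none
Why: Proposed new method: in the buffered fluorinated alcohol the mesylate ionises with help from the cyclopropane bond C8–C2, which lies antiperiplanar to C3–O, so that C2 shifts to C3 with inversion and the charge settles on C8 as a tertiary 1-methylcyclobutyl cation, which C9 of the tethered enol silane then captures with loss of the silyl group to give the C10 ketone. The closest known reactions are the solvolytic rearrangement of (1-methylcyclopropyl)carbinyl sulfonates to 1-methylcyclobutyl products and cation–olefin cyclisations terminated by silyl enol ethers, but their union in one step on such a substrate is without precedent. The cyclobutane arises by a 1,2-alkyl shift (three- to four-membered ring expansion) and the seven-membered ring closes by attack of the enol ether terminus on the cyclobutyl cation, 7-endo with respect to the enol ether double bond. C3 is fixed by backside entry of C2 anti to the leaving group, and C8 by the tether, which hangs from the exo position of C2 and can reach only the lobe that C2 has just left, so that C9 replaces C2 with retention and the C8 methyl group ends syn to the C4–C5–C6 bridge. The step needs migration of C8–C2 rather than the ring-fusion bond C8–C7 and C–C capture at C8 ahead of solvent capture or proton loss; the first is secured by the antiperiplanar alignment, the electron-poor ketal carbon on C7 and the strain of the alternative bicyclo[2.1.1]hexane, the second by the weakly nucleophilic solvent, the hindered pyridine buffer and the proximity of the nucleophile.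

Step 24
Reactants: 30 tricyclic C10 ketone with C6 ethylene ketal, 11-TBSO and 12-TBSO groups (1S,2S,3S,4R,7R,8R,11S)
Product: 31 tricyclic 6,10-dione with free 11- and 12-hydroxyls (1S,2S,3S,4R,7R,8R,11S)
Conditions: HF (48% aq), MeCN, 0 → 25 °C
Reagents that add atoms: water O
Why: Acidic global deprotection, in which aqueous HF cleaves both silyl ethers and hydrolyses the dioxolane, leaving the carbon skeleton and all stereocentres unchanged.

Step 25
Reactants: 31 tricyclic 6,10-dione with free 11- and 12-hydroxyls (1S,2S,3S,4R,7R,8R,11S)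
Product: 32 tricyclic 10,11,12-triol 6-ketone (1S,2S,3S,4R,7R,8R,10S,11S)
Conditions: Me4NBH(OAc)3, MeCN/AcOH, −20 °C
Reagents that add atoms: none
Why: Hydroxyl-directed triacetoxyborohydride reduction (Saksena–Evans reduction), in which the C11 hydroxyl binds boron and delivers hydride to the neighbouring C10 carbonyl from its own face to give the trans diol (C10 S), while the C6 ketone, which has no hydroxyl within reach, is not reduced.

Step 26
Reactants: 32 tricyclic 10,11,12-triol 6-ketone (1S,2S,3S,4R,7R,8R,10S,11S); 33 angelic acid [(2Z)-2-methylbut-2-enoic acid]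
Product: 35 CNP0214984.1 (tris-angelate of 32), via mixed anhydride 34 (not isolated)
Conditions: 33 (6 equiv), 2,4,6-trichlorobenzoyl chloride (6 equiv), Et3N (7 equiv), toluene, 25 °C; then 32 (1 equiv), 80 °C, until the C11 hydroxyl is consumed
Reagents that add atoms: angelic acid 33 (second equivalent) C/C=C(/C)C(=O)O; angelic acid 33 (third equivalent) C/C=C(/C)C(=O)O
Why: Exhaustive Yamaguchi esterification, in which three equivalents of the mixed 2,4,6-trichlorobenzoic anhydride of angelic acid (made in excess) acylate the primary C12 hydroxyl and the secondary C10 and C11 hydroxyls in turn, each at the less hindered angeloyl carbonyl, a method that esterifies hindered alcohols without Z to E isomerisation of the angelate when no nucleophilic catalyst is added.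

**Compound list**

1 | (S)-2-(benzyloxy)propanal | C[C@H](OCc1ccccc1)C=O | starting material
2 | 1-methoxy-1-(trimethylsilyloxy)prop-1-ene (E/Z mixture) | CC=C(OC)O[Si](C)(C)C | starting material
3 | methyl (3S,4S)-4-(benzyloxy)-3-hydroxy-2-methylpentanoate (C2 epimers) | C[C@H](OCc1ccccc1)[C@@H](O)C(C)C(=O)OC | intermediate
4 | dilithium alkoxide–enolate of 3 | C[C@H](OCc1ccccc1)[C@@H]([O-])C(C)=C([O-])OC.[Li+].[Li+] | intermediate
5 | methyl (2R)-2-[(1S,2S)-2-(benzyloxy)-1-hydroxypropyl]-2-methylpent-4-enoate | C[C@H](OCc1ccccc1)[C@@H](O)[C@](C)(C(=O)OC)CC=C | intermediate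
6 | (2S,3S,4S)-4-(benzyloxy)-2-methyl-2-(prop-2-en-1-yl)pentane-1,3-diol | C[C@H](OCc1ccccc1)[C@@H](O)[C@](C)(CO)CC=C | intermediate
7 | (2S,3S,4S)-4-(BnO)-1,3-bis(TBSO)-2-methyl-2-(prop-2-en-1-yl)pentane | C[C@H](OCc1ccccc1)[C@@H](O[Si](C)(C)C(C)(C)C)[C@](C)(CO[Si](C)(C)C(C)(C)C)CC=C | intermediate
8 | (2S,3S,4S)-4-(BnO)-1,3-bis(TBSO)-2-methyl-2-[(1E)-prop-1-en-1-yl]pentane | C[C@H](OCc1ccccc1)[C@@H](O[Si](C)(C)C(C)(C)C)[C@](C)(CO[Si](C)(C)C(C)(C)C)/C=C/C | intermediate
9 | 3-A-5-methyl-1,2,4-trioxolane (ozonide of 8, ring carbons unassigned) | C[C@H](OCc1ccccc1)[C@@H](O[Si](C)(C)C(C)(C)C)[C@](C)(CO[Si](C)(C)C(C)(C)C)C1OOC(C)O1 | intermediate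
10 | (2S,3S,4S)-4-(BnO)-3-(TBSO)-2-[(TBSO)methyl]-2-methylpentanal | C[C@H](OCc1ccccc1)[C@@H](O[Si](C)(C)C(C)(C)C)[C@](C)(CO[Si](C)(C)C(C)(C)C)C=O | intermediate
11 | ethyl (2E,4S,5S,6S)-6-(BnO)-5-(TBSO)-4-[(TBSO)methyl]-2,4-dimethylhept-2-enoate | C[C@H](OCc1ccccc1)[C@@H](O[Si](C)(C)C(C)(C)C)[C@](C)(CO[Si](C)(C)C(C)(C)C)/C=C(\C)C(=O)OCC | intermediate
12 | (2E,4S,5S,6S)-6-(BnO)-5-(TBSO)-4-[(TBSO)methyl]-2,4-dimethylhept-2-en-1-ol | C[C@H](OCc1ccccc1)[C@@H](O[Si](C)(C)C(C)(C)C)[C@](C)(CO[Si](C)(C)C(C)(C)C)/C=C(\C)CO | intermediate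
13 | bromoacetate of 12 | C[C@H](OCc1ccccc1)[C@@H](O[Si](C)(C)C(C)(C)C)[C@](C)(CO[Si](C)(C)C(C)(C)C)/C=C(\C)COC(=O)CBr | intermediate
14 | diazoacetate of 12 | C[C@H](OCc1ccccc1)[C@@H](O[Si](C)(C)C(C)(C)C)[C@](C)(CO[Si](C)(C)C(C)(C)C)/C=C(\C)COC(=O)C=[N+]=[N-] | intermediate
15 | (1R,5S,6R)-6-A-5-methyl-3-oxabicyclo[3.1.0]hexan-2-one | C[C@H](OCc1ccccc1)[C@@H](O[Si](C)(C)C(C)(C)C)[C@](C)(CO[Si](C)(C)C(C)(C)C)[C@@H]1[C@H]2C(=O)OC[C@@]12C | intermediate
16 | (1R,2S,3R)-3-A-2-(hydroxymethyl)-N-methoxy-N,2-dimethylcyclopropane-1-carboxamide | C[C@H](OCc1ccccc1)[C@@H](O[Si](C)(C)C(C)(C)C)[C@](C)(CO[Si](C)(C)C(C)(C)C)[C@@H]1[C@@H](C(=O)N(C)OC)[C@@]1(C)CO | intermediate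
17 | (1R,2S,3S)-3-A-2-formyl-N-methoxy-N,2-dimethylcyclopropane-1-carboxamide | C[C@H](OCc1ccccc1)[C@@H](O[Si](C)(C)C(C)(C)C)[C@](C)(CO[Si](C)(C)C(C)(C)C)[C@@H]1[C@@H](C(=O)N(C)OC)[C@@]1(C)C=O | intermediate
18 | (1R,2S,3R)-3-A-2-ethenyl-N-methoxy-N,2-dimethylcyclopropane-1-carboxamide | C[C@H](OCc1ccccc1)[C@@H](O[Si](C)(C)C(C)(C)C)[C@](C)(CO[Si](C)(C)C(C)(C)C)[C@@H]1[C@@H](C(=O)N(C)OC)[C@@]1(C)C=C | intermediate
19 | 1-[(1R,2S,3R)-3-A-2-ethenyl-2-methylcyclopropyl]-3-methylbut-3-en-1-one | C[C@H](OCc1ccccc1)[C@@H](O[Si](C)(C)C(C)(C)C)[C@](C)(CO[Si](C)(C)C(C)(C)C)[C@@H]1[C@@H](C(=O)CC(C)=C)[C@@]1(C)C=C | intermediate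
20 | (1R,6S,7R)-7-A-4,6-dimethylbicyclo[4.1.0]hept-4-en-2-one | C[C@H](OCc1ccccc1)[C@@H](O[Si](C)(C)C(C)(C)C)[C@](C)(CO[Si](C)(C)C(C)(C)C)[C@@H]1[C@H]2C(=O)CC(C)=C[C@@]12C | intermediate
21 | (1R,6S,7R)-7-A-4,6-dimethylspiro[bicyclo[4.1.0]hept-4-ene-2,2'-[1,3]dioxolane] | C[C@H](OCc1ccccc1)[C@@H](O[Si](C)(C)C(C)(C)C)[C@](C)(CO[Si](C)(C)C(C)(C)C)[C@@H]1[C@H]2C3(OCCO3)CC(C)=C[C@@]12C | intermediate
22 | [(1R,4R,5S,6S,7R)-7-A-4,6-dimethylspiro[bicyclo[4.1.0]heptane-2,2'-[1,3]dioxolan]-5-yl]borane | C[C@H](OCc1ccccc1)[C@@H](O[Si](C)(C)C(C)(C)C)[C@](C)(CO[Si](C)(C)C(C)(C)C)[C@@H]1[C@H]2C3(OCCO3)C[C@@H](C)[C@H](B)[C@@]12C | intermediate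
23 | (1R,4R,5S,6S,7R)-7-A-4,6-dimethylspiro[bicyclo[4.1.0]heptane-2,2'-[1,3]dioxolan]-5-ol | C[C@H](OCc1ccccc1)[C@@H](O[Si](C)(C)C(C)(C)C)[C@](C)(CO[Si](C)(C)C(C)(C)C)[C@@H]1[C@H]2C3(OCCO3)C[C@@H](C)[C@H](O)[C@@]12C | intermediate
24 | acetate of 23 | C[C@H](OCc1ccccc1)[C@@H](O[Si](C)(C)C(C)(C)C)[C@](C)(CO[Si](C)(C)C(C)(C)C)[C@@H]1[C@H]2C3(OCCO3)C[C@@H](C)[C@H](OC(C)=O)[C@@]12C | intermediate
25 | (1R,4R,5S,6S,7R)-7-[(2S,3S,4S)-1,3-bis(TBSO)-4-hydroxy-2-methylpentan-2-yl]-4,6-dimethylspiro[bicyclo[4.1.0]heptane-2,2'-[1,3]dioxolan]-5-yl acetate | C[C@H](O)[C@@H](O[Si](C)(C)C(C)(C)C)[C@](C)(CO[Si](C)(C)C(C)(C)C)[C@@H]1[C@H]2C3(OCCO3)C[C@@H](C)[C@H](OC(C)=O)[C@@]12C | intermediate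
26 | (1R,4R,5S,6S,7R)-7-[(2S,3S)-1,3-bis(TBSO)-2-methyl-4-oxopentan-2-yl]-4,6-dimethylspiro[bicyclo[4.1.0]heptane-2,2'-[1,3]dioxolan]-5-yl acetate | CC(=O)[C@@H](O[Si](C)(C)C(C)(C)C)[C@](C)(CO[Si](C)(C)C(C)(C)C)[C@@H]1[C@H]2C3(OCCO3)C[C@@H](C)[C@H](OC(C)=O)[C@@]12C | intermediate
27 | (1R,4R,5S,6S,7R)-7-B-4,6-dimethylspiro[bicyclo[4.1.0]heptane-2,2'-[1,3]dioxolan]-5-yl acetate | C=C(O[Si](C(C)C)(C(C)C)C(C)C)[C@@H](O[Si](C)(C)C(C)(C)C)[C@](C)(CO[Si](C)(C)C(C)(C)C)[C@@H]1[C@H]2C3(OCCO3)C[C@@H](C)[C@H](OC(C)=O)[C@@]12C | intermediate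
28 | (1R,4R,5S,6S,7R)-7-B-4,6-dimethylspiro[bicyclo[4.1.0]heptane-2,2'-[1,3]dioxolan]-5-ol | C=C(O[Si](C(C)C)(C(C)C)C(C)C)[C@@H](O[Si](C)(C)C(C)(C)C)[C@](C)(CO[Si](C)(C)C(C)(C)C)[C@@H]1[C@H]2C3(OCCO3)C[C@@H](C)[C@H](O)[C@@]12C | intermediate
29 | (1R,4R,5S,6S,7R)-7-B-4,6-dimethylspiro[bicyclo[4.1.0]heptane-2,2'-[1,3]dioxolan]-5-yl methanesulfonate | C=C(O[Si](C(C)C)(C(C)C)C(C)C)[C@@H](O[Si](C)(C)C(C)(C)C)[C@](C)(CO[Si](C)(C)C(C)(C)C)[C@@H]1[C@H]2C3(OCCO3)C[C@@H](C)[C@H](OS(C)(=O)=O)[C@@]12C | intermediate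
30 | tricyclic C10 ketone with C6 ethylene ketal, 11-TBSO and 12-TBSO groups (1S,2S,3S,4R,7R,8R,11S; tricyclo[5.4.0.0(2,8)]undecane skeleton) | CC(C)(C)[Si](C)(C)OC[C@]1(C)[C@H]2[C@@H]3[C@H](C)CC4(OCCO4)[C@H]2[C@]3(C)CC(=O)[C@H]1O[Si](C)(C)C(C)(C)C | intermediate
31 | tricyclic 6,10-dione with free 11- and 12-hydroxyls (1S,2S,3S,4R,7R,8R,11S) | OC[C@]1(C)[C@H]2[C@@H]3[C@H](C)CC(=O)[C@H]2[C@]3(C)CC(=O)[C@H]1O | intermediate
32 | tricyclic 10,11,12-triol 6-ketone (1S,2S,3S,4R,7R,8R,10S,11S) | OC[C@]1(C)[C@H]2[C@@H]3[C@H](C)CC(=O)[C@H]2[C@]3(C)C[C@H](O)[C@H]1O | intermediate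
33 | angelic acid, (2Z)-2-methylbut-2-enoic acid | C/C=C(/C)C(=O)O | starting material
34 | angelic 2,4,6-trichlorobenzoic anhydride | C/C=C(/C)C(=O)OC(=O)c1c(Cl)cc(Cl)cc1Cl | intermediate
35 | CNP0214984.1: 10,11-bis(angeloyloxy)-12-(angeloyloxy)-1,4,8-trimethyl tricyclic 6-ketone (1S,2S,3S,4R,7R,8R,10S,11S) | C/C=C(/C)C(=O)OC[C@]1(C)[C@H]2[C@@H]3[C@H](C)CC(=O)[C@H]2[C@]3(C)C[C@H](OC(=O)/C(C)=C\C)[C@H]1OC(=O)/C(C)=C\C | target

**Step count**

Total: 26 steps. Longest linear sequence: 26 steps (1 to 35); 2 and 33 enter as purchased materials, 33 in threefold molar amount in step 26.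

**Steps most likely to fail**

Step 23 (cationic ring expansion with enol silane capture). The cation may be taken by solvent or lose a proton before the seven-membered ring closes, the enol silane may be protodesilylated, or the nucleophile may engage the delocalised cation before the shift to C8 is complete. The fallback separates the two events and uses known reactions only. It sets out from ketone 26 and returns at 30. Methanolysis of the acetate (K2CO3, MeOH, 0 °C) should give the hydroxy ketone F1. SOCl2 and pyridine in CH2Cl2 should convert this cyclopropylcarbinol, by the known ion-pair rearrangement of (1-methylcyclopropyl)carbinyl derivatives, into the tertiary 1-methylcyclobutyl chloride F2; its configuration at C8 is of no consequence. Kinetic enolisation (LiN(iPr)2, Me3SiCl, THF, −78 °C) should give the trimethylsilyl enol ether F3. ZnCl2 in CH2Cl2 should then effect the known Lewis acid-mediated tert-alkylation of a silyl enol ether by a tertiary chloride, closing the seven-membered ring to 30.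

Step 10 (carbenoid cyclopropanation). The catalyst and the allylic quaternary centre may oppose each other and erode face selection, and the hindered alkene may react so slowly that carbene dimerisation takes over. The fallback forms the carbocycle and the cyclopropane together from a diazoketone; it sets out from 12 and returns at 21. CBr4 and PPh3 should give the allylic bromide F4. Coupling with methyl propiolate (CuI, K2CO3, NaI, DMF) should give the skipped enynoate F5. Syn addition of Me2CuLi at −78 °C should give the (2Z,5E)-dienoate F6, and LiOH the dienoic acid F7. Oxalyl chloride followed by diazomethane should give the diazoketone F8. Cu(acac)2 in hot toluene should close the bicyclic enone F9 by the classical copper-catalysed intramolecular cyclopropanation of unsaturated diazoketones; face selection here rests on the conformation about C1–C2 or, if that proves insufficient, on CuOTf with the chiral ligand 2,2'-(propane-2,2-diyl)bis[(4S)-4-tert-butyl-4,5-dihydrooxazole]. Ketalisation with ethylene glycol and TsOH, with the usual shift of the double bond out of conjugation, should return 21.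

Step 16 (hydroboration). Borane may approach from the cyclopropane face because the angular C8 methyl group shields the other side, or boron may end on C4; either would give the wrong C4 epimer or a tertiary alcohol. The fallback sets C4 by intramolecular delivery instead; it sets out from 21 and returns at 23. Dimethyldioxirane in acetone at −20 °C should give the epoxide F10, the small electrophilic oxidant being expected to attack anti to the cyclopropane. Diethylaluminium 2,2,6,6-tetramethylpiperidide, Et2Al(TMP), in toluene should open it to the exocyclic allylic alcohol F11 by removal of a methyl proton. Hydroxyl-directed hydrogenation with [Ir(cod)(PCy3)(py)]PF6 and H2 in CH2Cl2 should add hydrogen to C4 from the face of the C3 hydroxyl and give 23.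

**Further compounds**

F1 | step 23 | (1R,4R,5S,6S,7R)-7-[(2S,3S)-1,3-bis(TBSO)-2-methyl-4-oxopentan-2-yl]-4,6-dimethylspiro[bicyclo[4.1.0]heptane-2,2'-[1,3]dioxolan]-5-ol | CC(=O)[C@@H](O[Si](C)(C)C(C)(C)C)[C@](C)(CO[Si](C)(C)C(C)(C)C)[C@@H]1[C@H]2C3(OCCO3)C[C@@H](C)[C@H](O)[C@@]12C
F2 | step 23 | C8 chloride of the bicyclo[3.1.1]heptane (cyclobutane C2–C3–C8–C7, C6 ethylene ketal) carrying the C10 methyl ketone side chain on C2 | CC(=O)[C@@H](O[Si](C)(C)C(C)(C)C)[C@](C)(CO[Si](C)(C)C(C)(C)C)[C@H]1[C@@H]2[C@H](C)CC3(OCCO3)[C@H]1[C@]2(C)Cl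
F3 | step 23 | trimethylsilyl enol ether (C9=C10) of F2 | C=C(O[Si](C)(C)C)[C@@H](O[Si](C)(C)C(C)(C)C)[C@](C)(CO[Si](C)(C)C(C)(C)C)[C@H]1[C@@H]2[C@H](C)CC3(OCCO3)[C@H]1[C@]2(C)Cl
F4 | step 10 | (2E,4S,5S,6S)-6-(BnO)-1-bromo-5-(TBSO)-4-[(TBSO)methyl]-2,4-dimethylhept-2-ene | C[C@H](OCc1ccccc1)[C@@H](O[Si](C)(C)C(C)(C)C)[C@](C)(CO[Si](C)(C)C(C)(C)C)/C=C(\C)CBr
F5 | step 10 | methyl (5E,7S,8S,9S)-9-(BnO)-8-(TBSO)-7-[(TBSO)methyl]-5,7-dimethyldec-5-en-2-ynoate | C[C@H](OCc1ccccc1)[C@@H](O[Si](C)(C)C(C)(C)C)[C@](C)(CO[Si](C)(C)C(C)(C)C)/C=C(\C)CC#CC(=O)OC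
F6 | step 10 | methyl (2Z,5E,7S,8S,9S)-9-(BnO)-8-(TBSO)-7-[(TBSO)methyl]-3,5,7-trimethyldeca-2,5-dienoate | C[C@H](OCc1ccccc1)[C@@H](O[Si](C)(C)C(C)(C)C)[C@](C)(CO[Si](C)(C)C(C)(C)C)/C=C(\C)C/C(C)=C\C(=O)OC
F7 | step 10 | (2Z,5E,7S,8S,9S)-9-(BnO)-8-(TBSO)-7-[(TBSO)methyl]-3,5,7-trimethyldeca-2,5-dienoic acid | C[C@H](OCc1ccccc1)[C@@H](O[Si](C)(C)C(C)(C)C)[C@](C)(CO[Si](C)(C)C(C)(C)C)/C=C(\C)C/C(C)=C\C(=O)O
F8 | step 10 | (3Z,6E,8S,9S,10S)-10-(BnO)-9-(TBSO)-8-[(TBSO)methyl]-1-diazo-4,6,8-trimethylundeca-3,6-dien-2-one | C[C@H](OCc1ccccc1)[C@@H](O[Si](C)(C)C(C)(C)C)[C@](C)(CO[Si](C)(C)C(C)(C)C)/C=C(\C)C/C(C)=C\C(=O)C=[N+]=[N-]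
F9 | step 10 | (1R,6S,7R)-7-A-4,6-dimethylbicyclo[4.1.0]hept-3-en-2-one | C[C@H](OCc1ccccc1)[C@@H](O[Si](C)(C)C(C)(C)C)[C@](C)(CO[Si](C)(C)C(C)(C)C)[C@@H]1[C@H]2C(=O)C=C(C)C[C@@]12C
F10 | step 16 | C3–C4 epoxide of 21 with the oxygen anti to the cyclopropane | C[C@H](OCc1ccccc1)[C@@H](O[Si](C)(C)C(C)(C)C)[C@](C)(CO[Si](C)(C)C(C)(C)C)[C@@H]1[C@H]2C3(OCCO3)C[C@]4(C)O[C@@H]4[C@@]12C
F11 | step 16 | (1R,5S,6S,7R)-7-A-6-methyl-4-methylidenespiro[bicyclo[4.1.0]heptane-2,2'-[1,3]dioxolan]-5-ol | C[C@H](OCc1ccccc1)[C@@H](O[Si](C)(C)C(C)(C)C)[C@](C)(CO[Si](C)(C)C(C)(C)C)[C@@H]1[C@H]2C3(OCCO3)CC(=C)[C@H](O)[C@@]12C
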